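**Retrosynthetic overview**

1. The target comes from its 1,16-bis-silyl ether by fluoride desilylation.
2. Both rings come from an acyclic (6S,7S;10S,11S)-bis-epoxy C18 acid in one flask, as in the presumed biogenesis. The ε-lactone forms first (acid onto C7 of the 6,7-epoxide). The ether bridge forms second (C6–OH onto C11 of the glycidate), closing the oxepane and the 1,4-dioxan-2-one together.
3. The bis-epoxy acid comes from oxidation of a C18 epoxy alcohol, made by Sharpless epoxidation of a (10Z)-allylic alcohol.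
4. The (10Z)-allylic alcohol comes from a β-oxido ylide three-component union: C1–C10 epoxy aldehyde + C11–C16 phosphonium salt + CH2O.
5. The epoxy aldehyde comes from nerol (allylic oxidation, Sharpless epoxidation, two-carbon homologation). The phosphonium salt comes from a mono-Wittig reaction of a C4 bis-phosphonium salt with silyloxyacetone.

Numbering used in the text: geranylgeraniol-type chain C1–C16; C17, C18, C19, C20 are the carbons on C15, C11, C7, C3 (C18 becomes the lactone carbonyl). TBS = tert-butyldimethylsilyl, TBSO = its ether.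

**Route**

Step 1
Reactants: 1 nerol
Product: 2 neryl TBS ether
Conditions: TBSCl, imidazole, CH2Cl2, 0 °C → rt
Reagents that add atoms: tert-butyldimethylsilyl chloride, CC(C)(C)[Si](C)(C)Cl
Why: Standard silylation of a primary alcohol; the silyl ether survives the later organolithium and oxidation steps.

Step 2
Reactants: 2 neryl TBS ether
Product: 3 (2E,6Z)-8-(TBSO)-2,6-dimethylocta-2,6-dien-1-ol
Conditions: SeO2 (0.1 equiv), t-BuOOH, salicylic acid (0.1 equiv), CH2Cl2, rt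
Reagents that add atoms: tert-butyl hydroperoxide, CC(C)(C)OO
Why: SeO2-catalysed allylic oxidation (ene/[2,3] sequence) hydroxylates the E-methyl of the terminal trisubstituted alkene; the 2,3-alkene is deactivated by its allylic oxygen.

Step 3
Reactants: 3 (2E,6Z)-8-(TBSO)-2,6-dimethylocta-2,6-dien-1-ol
Product: 4 [(2S,3S)-3-{(3Z)-5-(TBSO)-3-methylpent-3-en-1-yl}-2-methyloxiran-2-yl]methanol
Conditions: Ti(OiPr)4 (0.1 equiv), L-(+)-diethyl tartrate (0.12 equiv), t-BuOOH, 4 Å MS, CH2Cl2, −20 °C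
Reagents that add atoms: tert-butyl hydroperoxide, CC(C)(C)OO
Why: Sharpless asymmetric epoxidation of an (E)-2-methyl allylic alcohol; L-(+)-tartrate gives the (2S,3S)-epoxide, which fixes C6 and C7 as 6S,7S, and only the alkene bearing a free allylic OH reacts.

Step 4
Reactants: 4 [(2S,3S)-3-{(3Z)-5-(TBSO)-3-methylpent-3-en-1-yl}-2-methyloxiran-2-yl]methanol
Product: 6 3-[(2S,3S)-3-{(3Z)-5-(TBSO)-3-methylpent-3-en-1-yl}-2-methyloxiran-2-yl]propanal, via epoxy triflate 5 (not isolated)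
Conditions: Tf2O, 2,6-lutidine, CH2Cl2, −78 °C; then LiCH2CH=N-tBu (3 equiv, from MeCH=N-tBu + LiN(iPr)2), THF, −78 → −30 °C; then aq. citric acid, 0 °C
Reagents that add atoms: N-tert-butylethanimine, CC=NC(C)(C)C; water, O
Why: SN2 alkylation of a metalloenamine (Stork-type) by a primary epoxy triflate, which cannot eliminate because the neighbouring epoxide carbon is quaternary; mild imine hydrolysis frees the aldehyde and the epoxide stereocentres are untouched.

Step 5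
Reactants: 7 butane-1,4-diylbis(triphenylphosphonium) dibromide; 8 1-(TBSO)propan-2-one
Product: 9 {(4Z)-6-(TBSO)-5-methylhex-4-en-1-yl}triphenylphosphonium bromide
Conditions: 7 (2.5 equiv), KN(SiMe3)2 (1.0 equiv per 8), THF, 0 °C; then 8, −78 °C → rt
Reagents that add atoms: none
Why: Wittig reaction of a non-stabilised ylide with an α-silyloxy ketone places the CH2O group cis to the chain (14Z); excess bis-salt with one equivalent of base limits olefination to one phosphonium end.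

Step 6
Reactants: 9 {(4Z)-6-(TBSO)-5-methylhex-4-en-1-yl}triphenylphosphonium bromide; 6 3-[(2S,3S)-3-{(3Z)-5-(TBSO)-3-methylpent-3-en-1-yl}-2-methyloxiran-2-yl]propanal
Product: 11 (2Z)-5-[(2S,3S)-3-{(3Z)-5-(TBSO)-3-methylpent-3-en-1-yl}-2-methyloxiran-2-yl]-2-{(3Z)-5-(TBSO)-4-methylpent-3-en-1-yl}pent-2-en-1-ol, via lithium β-oxido ylide 10 (not isolated)
Conditions: n-BuLi (1.0 equiv), THF, 0 °C; 6, −78 °C; s-BuLi (1.1 equiv), −78 → −30 °C; (CH2O)n, −30 °C → rt
Reagents that add atoms: formaldehyde (as paraformaldehyde), C=O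
Why: β-Oxido ylide (Corey–Schlosser type) three-component olefination: the lithium betaine is deprotonated, hydroxymethylated, and eliminates with the oxygen of 6, so the new CH2OH (C18) ends cis to C9 (10Z); no stereocentre is formed.

Step 7
Reactants: 11 (2Z)-5-[(2S,3S)-3-{(3Z)-5-(TBSO)-3-methylpent-3-en-1-yl}-2-methyloxiran-2-yl]-2-{(3Z)-5-(TBSO)-4-methylpent-3-en-1-yl}pent-2-en-1-ol
Product: 12 [(2R,3S)-3-{2-[(2S,3S)-3-{(3Z)-5-(TBSO)-3-methylpent-3-en-1-yl}-2-methyloxiran-2-yl]ethyl}-2-{(3Z)-5-(TBSO)-4-methylpent-3-en-1-yl}oxiran-2-yl]methanol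
Conditions: Ti(OiPr)4 (0.2 equiv), D-(−)-diethyl tartrate (0.24 equiv), t-BuOOH, 4 Å MS, CH2Cl2, −20 °C
Reagents that add atoms: tert-butyl hydroperoxide, CC(C)(C)OO
Why: Sharpless asymmetric epoxidation is specific for the one free allylic alcohol; D-(−)-tartrate on this Z-alkene gives the (2R,3S)-epoxide, i.e. the C10 oxygen in its final 10S configuration and the C11 oxygen on the face that will later be displaced.

Step 8
Reactants: 12 [(2R,3S)-3-{2-[(2S,3S)-3-{(3Z)-5-(TBSO)-3-methylpent-3-en-1-yl}-2-methyloxiran-2-yl]ethyl}-2-{(3Z)-5-(TBSO)-4-methylpent-3-en-1-yl}oxiran-2-yl]methanol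
Product: 14 (2S,3S)-3-{2-[(2S,3S)-3-{(3Z)-5-(TBSO)-3-methylpent-3-en-1-yl}-2-methyloxiran-2-yl]ethyl}-2-{(3Z)-5-(TBSO)-4-methylpent-3-en-1-yl}oxirane-2-carboxylic acid, via epoxy aldehyde 13 (not isolated)
Conditions: TEMPO (0.1 equiv), PhI(OAc)2, CH2Cl2, rt; then NaClO2, NaH2PO4, 2-methyl-2-butene, t-BuOH/H2O, 0 °C
Reagents that add atoms: sodium chlorite, [Na+].[O-]Cl=O
Why: Oxoammonium oxidation followed by Pinnick oxidation takes the primary epoxy alcohol to the acid; the α-carbon is quaternary so it cannot epimerise, and alkenes, epoxides and silyl ethers are tolerated (the acid is used cold and at once).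

Step 9
Reactants: 14 (2S,3S)-3-{2-[(2S,3S)-3-{(3Z)-5-(TBSO)-3-methylpent-3-en-1-yl}-2-methyloxiran-2-yl]ethyl}-2-{(3Z)-5-(TBSO)-4-methylpent-3-en-1-yl}oxirane-2-carboxylic acid
Product: 16 (1R,2S,5R,9S)-9-{(3Z)-5-(TBSO)-3-methylpent-3-en-1-yl}-1-{(3Z)-5-(TBSO)-4-methylpent-3-en-1-yl}-2-hydroxy-5-methyl-6,8-dioxabicyclo[3.2.2]nonan-7-one, via hydroxy epoxy lactone 15 (not isolated)
Conditions: CSA (0.1 equiv), CH2Cl2, 0 °C; then DBU (2 equiv), MeCN, 40 °C
Reagents that add atoms: none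
Why: Proposed new method: the acid opens the more basic 6,7-epoxide at its tertiary carbon C7 (7-exo, Markovnikov, inversion to 7R; closest known type: acid-catalysed lactonisation of epoxy acids), which ties O7 into ε-lactone 15 and frees the 6S hydroxyl on the face opposite the glycidate oxygen; base then drives a transannular SN2 attack of that hydroxyl on C11, whose C–O bond stands roughly perpendicular to the planar lactone carbonyl and is activated like an α-halo carbonyl (closest known types: α-opening of α,β-epoxy lactones and α,β-epoxy ketones by heteronucleophiles, and SN2 at quaternary α-carbonyl carbons of cyclic sulfamidates), giving inversion to 11R and leaving the epoxide oxygen as the 10S alcohol.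

Step 10
Reactants: 16 (1R,2S,5R,9S)-9-{(3Z)-5-(TBSO)-3-methylpent-3-en-1-yl}-1-{(3Z)-5-(TBSO)-4-methylpent-3-en-1-yl}-2-hydroxy-5-methyl-6,8-dioxabicyclo[3.2.2]nonan-7-one
Product: 17 (1R,2S,5R,9S)-2-hydroxy-9-[(3Z)-5-hydroxy-3-methylpent-3-en-1-yl]-1-[(3Z)-5-hydroxy-4-methylpent-3-en-1-yl]-5-methyl-6,8-dioxabicyclo[3.2.2]nonan-7-one (target)
Conditions: HF·pyridine, pyridine/THF, 0 °C → rt
Reagents that add atoms: none
Why: Buffered fluoride desilylation removes both primary allylic TBS ethers without touching the hindered lactone, the β-hydroxy group or the Z-alkenes.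

**Compound list**

1 | nerol, (2Z)-3,7-dimethylocta-2,6-dien-1-ol | CC(C)=CCC/C(C)=C\CO | starting material
2 | neryl TBS ether, tert-butyl{[(2Z)-3,7-dimethylocta-2,6-dien-1-yl]oxy}dimethylsilane | CC(C)=CCC/C(C)=C\CO[Si](C)(C)C(C)(C)C | intermediate
3 | (2E,6Z)-8-[(tert-butyldimethylsilyl)oxy]-2,6-dimethylocta-2,6-dien-1-ol | OC/C(C)=C/CC/C(C)=C\CO[Si](C)(C)C(C)(C)C | intermediate
4 | [(2S,3S)-3-{(3Z)-5-[(tert-butyldimethylsilyl)oxy]-3-methylpent-3-en-1-yl}-2-methyloxiran-2-yl]methanol | OC[C@]1(C)O[C@H]1CC/C(C)=C\CO[Si](C)(C)C(C)(C)C | intermediate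
5 | trifluoromethanesulfonate of 4 (epoxy triflate) | O=S(=O)(OC[C@]1(C)O[C@H]1CC/C(C)=C\CO[Si](C)(C)C(C)(C)C)C(F)(F)F | intermediate (not isolated)
6 | 3-[(2S,3S)-3-{(3Z)-5-[(tert-butyldimethylsilyl)oxy]-3-methylpent-3-en-1-yl}-2-methyloxiran-2-yl]propanal (C1–C10 epoxy aldehyde, 6S,7S) | O=CCC[C@]1(C)O[C@H]1CC/C(C)=C\CO[Si](C)(C)C(C)(C)C | intermediate
7 | butane-1,4-diylbis(triphenylphosphonium) dibromide | [Br-].[Br-].C(CC[P+](c1ccccc1)(c1ccccc1)c1ccccc1)C[P+](c1ccccc1)(c1ccccc1)c1ccccc1 | starting material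
8 | 1-[(tert-butyldimethylsilyl)oxy]propan-2-one | CC(=O)CO[Si](C)(C)C(C)(C)C | starting material
9 | {(4Z)-6-[(tert-butyldimethylsilyl)oxy]-5-methylhex-4-en-1-yl}triphenylphosphonium bromide | [Br-].C/C(CO[Si](C)(C)C(C)(C)C)=C/CCC[P+](c1ccccc1)(c1ccccc1)c1ccccc1 | intermediate
10 | lithium β-oxido ylide from 9 and 6 (oxido carbon C10 unassigned, lost on elimination) | [Li+].[O-]C(CC[C@]1(C)O[C@H]1CC/C(C)=C\CO[Si](C)(C)C(C)(C)C)C(CC/C=C(/C)CO[Si](C)(C)C(C)(C)C)=P(c1ccccc1)(c1ccccc1)c1ccccc1 | intermediate (not isolated)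
11 | (2Z)-5-[(2S,3S)-3-{(3Z)-5-[(tert-butyldimethylsilyl)oxy]-3-methylpent-3-en-1-yl}-2-methyloxiran-2-yl]-2-{(3Z)-5-[(tert-butyldimethylsilyl)oxy]-4-methylpent-3-en-1-yl}pent-2-en-1-ol | OC/C(CC/C=C(/C)CO[Si](C)(C)C(C)(C)C)=C\CC[C@]1(C)O[C@H]1CC/C(C)=C\CO[Si](C)(C)C(C)(C)C | intermediate
12 | [(2R,3S)-3-{2-[(2S,3S)-3-{(3Z)-5-[(tert-butyldimethylsilyl)oxy]-3-methylpent-3-en-1-yl}-2-methyloxiran-2-yl]ethyl}-2-{(3Z)-5-[(tert-butyldimethylsilyl)oxy]-4-methylpent-3-en-1-yl}oxiran-2-yl]methanol | OC[C@@]1(CC/C=C(/C)CO[Si](C)(C)C(C)(C)C)O[C@H]1CC[C@]2(C)O[C@H]2CC/C(C)=C\CO[Si](C)(C)C(C)(C)C | intermediate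
13 | (2S,3S)-oxirane-2-carbaldehyde corresponding to 12 (C18 aldehyde) | O=C[C@@]1(CC/C=C(/C)CO[Si](C)(C)C(C)(C)C)O[C@H]1CC[C@]2(C)O[C@H]2CC/C(C)=C\CO[Si](C)(C)C(C)(C)C | intermediate (not isolated)
14 | (2S,3S)-3-{2-[(2S,3S)-3-{(3Z)-5-[(tert-butyldimethylsilyl)oxy]-3-methylpent-3-en-1-yl}-2-methyloxiran-2-yl]ethyl}-2-{(3Z)-5-[(tert-butyldimethylsilyl)oxy]-4-methylpent-3-en-1-yl}oxirane-2-carboxylic acid | OC(=O)[C@@]1(CC/C=C(/C)CO[Si](C)(C)C(C)(C)C)O[C@H]1CC[C@]2(C)O[C@H]2CC/C(C)=C\CO[Si](C)(C)C(C)(C)C | intermediate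
15 | (1S,4R,7S)-4-{(1S,4Z)-6-[(tert-butyldimethylsilyl)oxy]-1-hydroxy-4-methylhex-4-en-1-yl}-4-methyl-1-{(3Z)-5-[(tert-butyldimethylsilyl)oxy]-4-methylpent-3-en-1-yl}-3,8-dioxabicyclo[5.1.0]octan-2-one | O=C1O[C@@](C)([C@@H](O)CC/C(C)=C\CO[Si](C)(C)C(C)(C)C)CC[C@@H]2O[C@]12CC/C=C(/C)CO[Si](C)(C)C(C)(C)C | intermediate (not isolated)
16 | (1R,2S,5R,9S)-9-{(3Z)-5-[(tert-butyldimethylsilyl)oxy]-3-methylpent-3-en-1-yl}-1-{(3Z)-5-[(tert-butyldimethylsilyl)oxy]-4-methylpent-3-en-1-yl}-2-hydroxy-5-methyl-6,8-dioxabicyclo[3.2.2]nonan-7-one | C/C(=C/CC[C@@]12O[C@@H](CC/C(C)=C\CO[Si](C)(C)C(C)(C)C)[C@@](C)(CC[C@@H]1O)OC2=O)CO[Si](C)(C)C(C)(C)C | intermediate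
17 | (1R,2S,5R,9S)-2-hydroxy-9-[(3Z)-5-hydroxy-3-methylpent-3-en-1-yl]-1-[(3Z)-5-hydroxy-4-methylpent-3-en-1-yl]-5-methyl-6,8-dioxabicyclo[3.2.2]nonan-7-one | C/C(=C/CC[C@@]12O[C@@H](CC/C(C)=C\CO)[C@@](C)(CC[C@@H]1O)OC2=O)CO | target

**Step count**

Total steps: 10. Longest linear sequence: 9 (steps 1–4, then 6–10).

**Steps most likely to fail, with fallbacks**

Step 9 (second ring closure). This is the weakest step: glycidic esters are normally opened at the β-carbon, so the C6 hydroxyl of 15 may attack C10 instead of C11, and under base an acyl shift followed by tetrahydrofuran formation is also possible. The fallback avoids any α-opening and makes the C11–O–C6 bond from the other side. It sets out from 11, which is epoxidised with L-(+)-diethyl tartrate in place of the D-ester to give the diastereomeric (2S,3R)-epoxy alcohol F1. Oxidation as in step 8 passes through epoxy aldehyde F2 to the (2R,3R)-epoxy acid F3. CSA lactonisation as in the first half of step 9 gives hydroxy epoxy lactone F4, in which the glycidate oxygen now lies on the same face as the C6 carbinol. Dess–Martin periodinane oxidises the C6 alcohol to keto epoxy lactone F5. Sc(OTf)3 in wet MeCN hydrates the glycidate at C10 (its normal β-position, inversion to 10S), and the freed tertiary C11 hydroxyl adds to the C6 ketone to give bridged hemiketal F6. Et3SiH with BF3·OEt2 at −78 °C reduces the bridged oxocarbenium ion from the less hindered lactone-side face, which gives the 9S ether, i.e. 16, where the route is rejoined.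

Step 6 (β-oxido ylide coupling). The three-component olefination needs exact stoichiometry and temperature control, and the betaine can collapse to the disubstituted alkene before hydroxymethylation. The fallback sets out from 9 and 6. The ylide of 9 (n-BuLi) is iodinated with I2 at −78 °C to α-iodophosphonium salt F7, and NaN(SiMe3)2 regenerates the iodo-ylide. Its Z-selective Wittig reaction with 6 gives vinyl iodide F8 (iodine on C11, cis to C9). Iodine–lithium exchange with t-BuLi in Et2O at −78 °C (retention) and addition of paraformaldehyde give 11, where the route is rejoined.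

Step 4 (alkylation of the epoxy triflate). SN2 at a CH2 flanked by a quaternary epoxide carbon is slow, and the basic metalloenamine may attack the triflyl sulfur or the epoxide. The fallback sets out from 3 and makes the C8–C9 bond before any epoxide is present. Appel bromination (CBr4, PPh3) gives allylic bromide F9, and LiCH2CO2tBu displaces it to give tert-butyl ester F10. The 6,7-alkene, the only one without an allylic oxygen, is then epoxidised with KHSO5 (as 2KHSO5·KHSO4·K2SO4) and the L-fructose-derived enantiomer of the Shi ketone to the (6S,7S)-epoxy ester F11. iBu2AlH at −78 °C gives 6, where the route is rejoined.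

**Further compounds**

F1 | step 9 | [(2S,3R)-3-{2-[(2S,3S)-3-{(3Z)-5-(TBSO)-3-methylpent-3-en-1-yl}-2-methyloxiran-2-yl]ethyl}-2-{(3Z)-5-(TBSO)-4-methylpent-3-en-1-yl}oxiran-2-yl]methanol | OC[C@]1(CC/C=C(/C)CO[Si](C)(C)C(C)(C)C)O[C@@H]1CC[C@]2(C)O[C@H]2CC/C(C)=C\CO[Si](C)(C)C(C)(C)C
F2 | step 9 | (2R,3R)-oxirane-2-carbaldehyde corresponding to F1 | O=C[C@]1(CC/C=C(/C)CO[Si](C)(C)C(C)(C)C)O[C@@H]1CC[C@]2(C)O[C@H]2CC/C(C)=C\CO[Si](C)(C)C(C)(C)C
F3 | step 9 | (2R,3R)-oxirane-2-carboxylic acid corresponding to F1 | OC(=O)[C@]1(CC/C=C(/C)CO[Si](C)(C)C(C)(C)C)O[C@@H]1CC[C@]2(C)O[C@H]2CC/C(C)=C\CO[Si](C)(C)C(C)(C)C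
F4 | step 9 | (1R,4R,7R)-4-{(1S,4Z)-6-(TBSO)-1-hydroxy-4-methylhex-4-en-1-yl}-4-methyl-1-{(3Z)-5-(TBSO)-4-methylpent-3-en-1-yl}-3,8-dioxabicyclo[5.1.0]octan-2-one | O=C1O[C@@](C)([C@@H](O)CC/C(C)=C\CO[Si](C)(C)C(C)(C)C)CC[C@H]2O[C@@]12CC/C=C(/C)CO[Si](C)(C)C(C)(C)C
F5 | step 9 | C6 ketone of F4 (keto epoxy lactone) | O=C1O[C@@](C)(C(=O)CC/C(C)=C\CO[Si](C)(C)C(C)(C)C)CC[C@H]2O[C@@]12CC/C=C(/C)CO[Si](C)(C)C(C)(C)C
F6 | step 9 | 9-hydroxy derivative of 16 (bridged hemiketal, both configurations at C9) | C/C(=C/CC[C@@]12OC(O)(CC/C(C)=C\CO[Si](C)(C)C(C)(C)C)[C@@](C)(CC[C@@H]1O)OC2=O)CO[Si](C)(C)C(C)(C)C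
F7 | step 6 | {(4Z)-6-(TBSO)-1-iodo-5-methylhex-4-en-1-yl}triphenylphosphonium iodide (racemic at C1) | [I-].C/C(CO[Si](C)(C)C(C)(C)C)=C/CCC(I)[P+](c1ccccc1)(c1ccccc1)c1ccccc1
F8 | step 6 | (Z)-vinyl iodide: 11 with iodine in place of the CH2OH group | I/C(CC/C=C(/C)CO[Si](C)(C)C(C)(C)C)=C\CC[C@]1(C)O[C@H]1CC/C(C)=C\CO[Si](C)(C)C(C)(C)C
F9 | step 4 | {[(2Z,6E)-8-bromo-3,7-dimethylocta-2,6-dien-1-yl]oxy}(tert-butyl)dimethylsilane | BrC/C(C)=C/CC/C(C)=C\CO[Si](C)(C)C(C)(C)C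
F10 | step 4 | tert-butyl (4E,8Z)-10-(TBSO)-4,8-dimethyldeca-4,8-dienoate | CC(C)(C)OC(=O)CC/C(C)=C/CC/C(C)=C\CO[Si](C)(C)C(C)(C)C
F11 | step 4 | tert-butyl 3-[(2S,3S)-3-{(3Z)-5-(TBSO)-3-methylpent-3-en-1-yl}-2-methyloxiran-2-yl]propanoate | CC(C)(C)OC(=O)CC[C@]1(C)O[C@H]1CC/C(C)=C\CO[Si](C)(C)C(C)(C)C
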